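Chroman numbering is used for the heterocycle and arene throughout (O1, C2, C3, C4, C4a, C5–C8, C8a). In systematic names the primed locants belong to the oxane or chroman ring.

## The problem

The target is a chroman whose C2 is a spiro carbon shared with a 3,3-dimethylbicyclo[2.2.1]heptane. O1 therefore sits on a fully substituted carbon flanked by a quaternary CMe2 carbon and a bridgehead. The arene is hexasubstituted: a diformylphloroglucinol with hydroxyls on C5 and C7, formyl groups on C6 and C8, and the third oxygen tied up as O1.

There are four stereocentres. The two bridgeheads come as a unit from the terpene and can control C2, because a nucleophile should approach the derived ketone from the exo face and leave O1 endo, as the target requires. C4 carries the isobutyl group (cis to the CMe2 carbon across the pyran ring) and is separated from C2 by a methylene. It cannot be trusted to follow C2, so it is better brought in with a configuration set by a reagent.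

The tertiary alkyl aryl ether at C2 is the fragile point. Ionisation would give a cation next to CMe2 and a bridgehead, which is expected to undergo Wagner–Meerwein shifts, so strong Lewis or Brønsted acids, late O-demethylation and ether formation through a cation are all to be avoided. The free diformylphloroglucinol is electron-rich, chelating and easily oxidised, and should appear last.

The feature that opens the structure is that the arene (C4a, C5, C6, C7, C8, C8a) is a masked 1,3,5-triketone. Its O1–C8a–C4a edge can be carried as the cyclic enol ether of a β-keto ester on a finished spiro tetrahydropyran. The missing C5–C6 unit can then be added as a malonyl group, and the ring forms with free oxygen already on C5 and C7.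

## Retrosynthesis

**19 to 17 (C6–CHO and C8–CHO).** Both formyl carbons are removed from target 19, leading back to the 5,7-diol 17. The neighbouring choice, keeping the C6 carbon from the ring construction as an ester and reducing it, would need phenol protection, two redox steps, deprotection and a separate formylation at C8. Diol 17 has only two free ring positions, so one twofold formylation is regiochemically unambiguous. The forward reaction must formylate a phloroglucinol-type ring twice without strong acid.

**17 to 15 (C6–CO2Me).** The ester on C6 of 15 is treated as a traceless activating group. It is what makes the ring closure work in the key step, and 2,4,6-trioxygenated benzoic acids lose CO2 easily. The forward reaction is hydrolysis and decarboxylation in base, then mild acid.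

**15 to 11 and 12 (C4a–C5 and C6–C7; key disconnection).** Cutting these two bonds removes the whole arene and leaves the spiro enol ether 11, which already holds O1 on both C2 and C8a, plus commercial methyl malonyl chloride 12. Cutting O1–C8a or O1–C2 instead would require an aryl ether to be made at the hindered tertiary carbon, by a hindered alkoxide or through the cation the molecule cannot tolerate. Compound 11 has no aromatic ring and no phenol to protect. The forward reaction must acylate C4a (the γ-carbon of a 3-alkoxy enoate) and not C8, and must then close C6 onto the ester carbon C7 through carbon, not oxygen.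

**11 to 8 and 9 (C8a=C8).** The exocyclic alkene is cut to lactone 8 and methyl acetate 9. Ester-enolate addition to a lactone and dehydration of the hemiketal is the standard entry to such ylidene acetates, whereas phosphorus olefination of lactones is unreliable. The forward reaction must give the conjugated exocyclic isomer with E geometry, which is expected to be the thermodynamic one.

**8 to 3 and 6 (C2–C3 and the acyl C8a–O1 bond).** This joins ketone 3 to the four-carbon iodo ester 6 and sets C2. C4 is already present in 6, so the two stereocentres are set independently and only one diastereomer can form if attack is exo. The alternative of adding a small nucleophile to 3 and installing the isobutyl group later by conjugate addition would make C4 depend on C2, most likely with the wrong sense (addition anti to CMe2). The forward reaction must add a β-branched primary carbon nucleophile to a hindered ketone. This is helped by 3 having no enolisable hydrogen, and the alkoxide then lactonises.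

**6 to 5 to 4 (C–I from C–CO2H; desymmetrisation).** The pyran needs four carbons between C2 and O1 (C3, C4, C4a, C8a), while a glutarate offers five. Reducing the acid arm of hemiester 5 would give a five-carbon chain and a seven-membered lactone. Iododecarboxylation excises that carbon and installs the halide in one step. Hemiester 5 comes from the prochiral, commercial anhydride 4 by catalytic enantioselective methanolysis, which is the only reagent-controlled stereochemical step of the route.

**3 to 1 (C=O from C=CH2).** Oxidative cleavage of the exocyclic alkene of (−)-camphene 1 gives 3 with both bridgeheads intact.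

## Roads not taken

**Alternative 1: aldol–SNAr cascade.**
- **Cut:** C2–C3 and O1–C8a, so that the carbonyl oxygen of 3 becomes O1.
- **Forward key step:** the lithium enolate of 1-(2-fluoro-4,6-dimethoxyphenyl)ethanone A1 would add to the exo face of 3. On warming in THF with DMPU the endo alkoxide would displace the ortho fluoride, giving the spiro chroman-4-one A2.
- **Merits:** the spiro chroman skeleton with O1 endo would be reached in two steps from 1, the arene is bought and not built, and no acid is involved.
- **Weak points:**
  - The aldolate from a methyl ketone enolate and a hindered ketone readily reverts, and the step that must trap it is a displacement by a neopentyl-type tertiary alkoxide on a ring bearing two methoxy donors.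
  - A2 has a carbonyl where the target has the isobutyl stereocentre. Olefination or addition–dehydration followed by hydrogenation would leave C4 to substrate control from C2 across a methylene, with no assurance of the sense.
  - The phenols emerge as methyl ethers, and the reagents that cleave them (BBr3, AlCl3) are those that ionise the C2–O1 bond.
- **Comparison:** in step count to the bicyclic core this road is clearly better (two steps against five to 11). The chosen plan sets against it a C4 centre fixed by reagent control before the rings are joined, phenols that are never protected, and no dependence on trapping an unfavourable aldol equilibrium.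

**Alternative 2: ring-closing metathesis across C3 and C4.**
- **Cut:** the C3–C4 bond, as a C3=C4 alkene.
- **Forward key step:** the second-generation Hoveyda–Grubbs catalyst, RuCl2(H2IMes)(=CH-C6H4-2-OiPr), would join the vinyl group on C2 and the 1,1-disubstituted styrene on C4a of diene A3 with loss of ethylene, giving the 2H-chromene A4.
- **Merits:** neutral, catalytic ring closure, and C2 set by exo addition of a small vinyl nucleophile to 3.
- **Weak points:**
  - A3 contains an aryl ether of the hindered tertiary endo carbinol, for which there is no dependable construction short of the cation or a difficult arylation.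
  - The metathesis joins a styrene flanked by two ortho substituents to a vinyl group on a quaternary carbon, both poor partners.
  - Hydrogenation of the trisubstituted alkene of A4 again leaves C4 to substrate control.
  - Methyl ether cleavage remains.
- **Comparison:** this road is no shorter than the chosen plan and shares the weaknesses of Alternative 1 at C4 and in deprotection. It is equal only in how C2 is set. The chosen plan makes O1–C2 by carbonyl addition, which is the easy way round.

**Alternative 3: anodic aryl C–H etherification by the endo carbinol.**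
- **Cut:** O1–C8a.
- **Forward key step:** anodic oxidation of the dimethoxyarene carbinol A5 (carbon anode, (CF3)2CHOH, Bu4NPF6, 2,6-lutidine) would give an arene radical cation, trapped by the tertiary hydroxyl at the ortho carbon to give the dimethoxy chroman A6.
- **Merits:** like the chosen plan, it sets C2 and C4 before the heterocycle is closed, so A6 would carry all four stereocentres. The C–O bond forms at the arene and not through a tertiary cation, and the arene is bought.
- **Weak points:**
  - C8a of A5 is meta to both methoxy groups, the position least activated in the radical cation, while the benzylic C4–H offers a competing deprotonation path.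
  - The product A6, with three oxygen donors, is more easily oxidised than A5, so over-oxidation is built in.
  - Methyl ether cleavage remains.
- **Comparison:** this road matches the chosen plan in stereochemical logic and is better in not having to construct the arene. The chosen plan sets against it a ring construction with classical precedent that delivers free phenols, at the cost of two extra steps (decarboxylation and formylation of both positions, not one).

Key step: step 6

**Assumptions.**
- Commercial (−)-camphene is taken at the highest available enantiomeric purity. Any antipode carried through would appear after step 4 as a diastereomer of 8 and be removed there.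
- The dihydroquinidine-based catalyst of step 2 is taken to favour the (S)-hemiester 5, by analogy with other 3-alkylglutaric anhydrides. If the opposite sense is found, the dihydroquinine pseudoenantiomer (DHQ)2AQN is used with no other change.

## Route

Step 1
Reactants: 1 (1S,4R)-(−)-camphene
Product: 3 (1R,4S)-3,3-dimethylbicyclo[2.2.1]heptan-2-one (camphenilone), via ozonide 2 (not isolated)
Conditions: O3, CH2Cl2, −78 °C; then Me2S, −78 → 20 °C
Reagents that add atoms: ozone, [O-][O+]=O
Why: Ozonolysis of the 1,1-disubstituted exocyclic alkene with reductive work-up. The bridgeheads are untouched, and the ketone has no enolisable hydrogen (bridgehead on one side, quaternary carbon on the other), so it cannot epimerise.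

Step 2
Reactants: 4 3-isobutylglutaric anhydride [4-(2-methylpropyl)oxane-2,6-dione]
Product: 5 (3S)-3-(2-methoxy-2-oxoethyl)-5-methylhexanoic acid
Conditions: (DHQD)2AQN [1,4-bis(dihydroquinidinyloxy)anthraquinone] (cat.), MeOH, Et2O, −40 °C
Reagents that add atoms: methanol, CO
Why: Cinchona-alkaloid-catalysed desymmetrising methanolysis of a prochiral cyclic anhydride (general-base catalysis by the quinuclidine nitrogen). The catalyst distinguishes the two enantiotopic carbonyl groups and so sets the centre that becomes C4.

Step 3
Reactants: 5 (3S)-3-(2-methoxy-2-oxoethyl)-5-methylhexanoic acid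
Product: 6 methyl (3R)-3-(iodomethyl)-5-methylhexanoate
Conditions: PhI(OAc)2, I2, PhH, hν, reflux
Reagents that add atoms: iodine, II
Why: Hunsdiecker-type iododecarboxylation through the acyl hypoiodite (Suárez variant); the primary radical is trapped by iodine and the stereocentre is not part of it. The change of descriptor from S to R reflects CIP priorities only.

Step 4
Reactants: 3 (1R,4S)-3,3-dimethylbicyclo[2.2.1]heptan-2-one; 6 methyl (3R)-3-(iodomethyl)-5-methylhexanoate
Product: 8 (1R,2R,4S,4'S)-3,3-dimethyl-4'-(2-methylpropyl)spiro[bicyclo[2.2.1]heptane-2,2'-oxan]-6'-one, via hydroxy ester 7 (not isolated)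
Conditions: SmI2, HMPA, THF, 0 → 25 °C
Reagents that add atoms: none
Why: Barbier reaction with SmI2: divalent samarium reduces the primary iodide to an alkylsamarium in the presence of the hindered but non-enolisable ketone, and the trivalent samarium alkoxide of 7 closes onto the methyl ester to give the six-membered lactone. The new centre C2 is set by the bicyclic skeleton, since the nucleophile should enter from the exo face (the side of the one-carbon bridge) and leave the oxygen endo; C4' comes unchanged from 6.

Step 5
Reactants: 8 (1R,2R,4S,4'S)-3,3-dimethyl-4'-(2-methylpropyl)spiro[bicyclo[2.2.1]heptane-2,2'-oxan]-6'-one; 9 methyl acetate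
Product: 11 methyl (2E)-2-[(1R,2R,4S,4'R)-3,3-dimethyl-4'-(2-methylpropyl)spiro[bicyclo[2.2.1]heptane-2,2'-oxan]-6'-ylidene]acetate, via hemiketal 10 (not isolated)
Conditions: MeOAc, LiN(iPr)2, THF, −78 °C, AcOH quench; then (CF3CO)2O, pyridine, CH2Cl2, 0 → 20 °C
Reagents that add atoms: none
Why: Claisen-type addition of lithio methyl acetate to the lactone carbonyl stops at the cyclic hemiketal; trifluoroacetylation and elimination toward the ester give the conjugated exocyclic enol ether. The E isomer (ester anti to O1, as in 3-alkoxycrotonates) is expected as the thermodynamic one, and the 4'R descriptor reflects changed CIP priorities, not a change at the centre.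

Step 6
Reactants: 11 methyl (2E)-2-[(1R,2R,4S,4'R)-3,3-dimethyl-4'-(2-methylpropyl)spiro[bicyclo[2.2.1]heptane-2,2'-oxan]-6'-ylidene]acetate; 12 methyl malonyl chloride (methyl 3-chloro-3-oxopropanoate)
Product: 15 methyl (1R,2R,4S,4'S)-5',7'-dihydroxy-3,3-dimethyl-4'-(2-methylpropyl)spiro[bicyclo[2.2.1]heptane-2,2'-chromane]-6'-carboxylate, via silyl dienol ether 13 (not isolated), via acyl enoate 14 (not isolated)
Conditions: LiN(iPr)2, THF, −78 °C, then Me3SiCl; evaporate; ClCOCH2CO2Me, CH2Cl2, −78 → 20 °C; evaporate; NaOMe, MeOH, 20 → 50 °C; aq. HCl work-up
Reagents that add atoms: none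
Why: γ-Deprotonation of the E-configured 3-alkoxy enoate at C4a (the methylene syn to the ester carbonyl) and O-silylation give the 1-methoxy-1-silyloxy-3-alkoxydiene 13, the cyclic counterpart of the dienes made in the same way from 3-methoxycrotonates. Such dienes react with acyl chlorides through their terminal carbon (vinylogous Mukaiyama-type acylation), so C4a–C5 forms and chlorotrimethylsilane is lost without any strong base that could turn the malonyl chloride into a ketene. In 14 the C6 methylene, flanked by the C5 ketone and its own ester, is the most acidic site, so methoxide generates the C6 enolate while the C7 ester stays un-enolised and electrophilic. This enolate attacks C7 in a 6-(enolexo)-exo-trig Claisen (Dieckmann) closure, methoxide leaves, and two enolisations give the arene; the closest known reaction type is the base-mediated cyclisation of 3,5-dioxopimelates and of protected 3,5,7-trioxo esters to phloroglucinol carboxylates. No stereocentre is created (the C4a centre of 14 is lost on aromatisation), and C2 and C4 carry no acidic hydrogen at any stage. The step needs γ- over α-acylation, which the silyl dienol ether secures through its more nucleophilic and less hindered terminus, and carbon over oxygen closure, which is secured because O-acylation to a 2-pyranone is reversible in NaOMe/MeOH whereas aromatisation is not. The E geometry of 11, or its equilibration through the C4a enolate of 14, places C7 syn to C4a, so only the six-membered ring can form and O1 stays bound to C2 and C8a throughout.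

Step 7
Reactants: 15 methyl (1R,2R,4S,4'S)-5',7'-dihydroxy-3,3-dimethyl-4'-(2-methylpropyl)spiro[bicyclo[2.2.1]heptane-2,2'-chromane]-6'-carboxylate
Product: 17 (1R,2R,4S,4'S)-3,3-dimethyl-4'-(2-methylpropyl)spiro[bicyclo[2.2.1]heptane-2,2'-chromane]-5',7'-diol, via carboxylic acid 16 (not isolated)
Conditions: KOH, H2O/ethylene glycol, 120 °C, Ar; then aq. HCl to pH 3, 20 → 50 °C
Reagents that add atoms: none
Why: Saponification followed by decarboxylation of the 2,6-dihydroxy-4-alkoxybenzoic acid, which loses CO2 on mild warming through ipso-protonation of the electron-rich ring (classical behaviour of phloroglucinolcarboxylic acids). The tertiary ether is inert to aqueous base and to dilute acid at this temperature, and no stereocentre is involved.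

Step 8
Reactants: 17 (1R,2R,4S,4'S)-3,3-dimethyl-4'-(2-methylpropyl)spiro[bicyclo[2.2.1]heptane-2,2'-chromane]-5',7'-diol
Product: 19 (1R,2R,4S,4'S)-5',7'-dihydroxy-3,3-dimethyl-4'-(2-methylpropyl)spiro[bicyclo[2.2.1]heptane-2,2'-chromane]-6',8'-dicarbaldehyde, via bis-iminium salt 18 (not isolated)
Conditions: POCl3, DMF, MeCN, 0 → 25 °C; then H2O, NaOAc, 50 °C
Reagents that add atoms: N,N-dimethylformamide, CN(C)C=O; water, O
Why: Twofold Vilsmeier–Haack formylation at the only free ring positions, C6 and C8, each activated by three oxygen donors, as in the preparation of 2,4-diformylphloroglucinol from phloroglucinol. The chloroiminium reagent and the buffered hydrolysis avoid the strong acids that would ionise the C2–O1 bond.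

## Compound list

1 | (1S,4R)-(−)-camphene [(1S,4R)-2,2-dimethyl-3-methylidenebicyclo[2.2.1]heptane] | C=C1[C@@H]2CC[C@@H](C2)C1(C)C | starting material
2 | ozonide of 1, (1R,4S)-3,3-dimethylspiro[bicyclo[2.2.1]heptane-2,3'-[1,2,4]trioxolane], spiro carbon not defined | C1OOC2(O1)[C@@H]1CC[C@@H](C1)C2(C)C | intermediate (not isolated)
3 | (1R,4S)-3,3-dimethylbicyclo[2.2.1]heptan-2-one (camphenilone) | O=C1[C@@H]2CC[C@@H](C2)C1(C)C | intermediate
4 | 3-isobutylglutaric anhydride [4-(2-methylpropyl)oxane-2,6-dione] | CC(C)CC1CC(=O)OC(=O)C1 | starting material
5 | (3S)-3-(2-methoxy-2-oxoethyl)-5-methylhexanoic acid | CC(C)C[C@H](CC(=O)OC)CC(=O)O | intermediate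
6 | methyl (3R)-3-(iodomethyl)-5-methylhexanoate | CC(C)C[C@H](CC(=O)OC)CI | intermediate
7 | methyl (3S)-3-{[(1R,2R,4S)-2-hydroxy-3,3-dimethylbicyclo[2.2.1]heptan-2-yl]methyl}-5-methylhexanoate (alkyl exo, hydroxyl endo) | CC(C)C[C@H](CC(=O)OC)C[C@@]1(O)[C@@H]2CC[C@@H](C2)C1(C)C | intermediate (not isolated)
8 | (1R,2R,4S,4'S)-3,3-dimethyl-4'-(2-methylpropyl)spiro[bicyclo[2.2.1]heptane-2,2'-oxan]-6'-one (ring oxygen endo, isobutyl cis to CMe2) | CC(C)C[C@H]1C[C@@]2(OC(=O)C1)[C@@H]1CC[C@@H](C1)C2(C)C | intermediate
9 | methyl acetate | COC(C)=O | starting material
10 | methyl 2-[(1R,2R,4S,4'S)-6'-hydroxy-3,3-dimethyl-4'-(2-methylpropyl)spiro[bicyclo[2.2.1]heptane-2,2'-oxan]-6'-yl]acetate, C6' not defined | CC(C)C[C@H]1C[C@@]2(OC(O)(CC(=O)OC)C1)[C@@H]1CC[C@@H](C1)C2(C)C | intermediate (not isolated)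
11 | methyl (2E)-2-[(1R,2R,4S,4'R)-3,3-dimethyl-4'-(2-methylpropyl)spiro[bicyclo[2.2.1]heptane-2,2'-oxan]-6'-ylidene]acetate | CC(C)C[C@H]1C[C@@]2(O/C(=C/C(=O)OC)C1)[C@@H]1CC[C@@H](C1)C2(C)C | intermediate
12 | methyl malonyl chloride (methyl 3-chloro-3-oxopropanoate) | COC(=O)CC(=O)Cl | starting material
13 | (1R,2R,4S,4'S)-6'-{2-methoxy-2-[(trimethylsilyl)oxy]ethenyl}-3,3-dimethyl-4'-(2-methylpropyl)-3',4'-dihydrospiro[bicyclo[2.2.1]heptane-2,2'-pyran], ketene acetal geometry not defined | CC(C)C[C@H]1C[C@@]2(OC(C=C(OC)O[Si](C)(C)C)=C1)[C@@H]1CC[C@@H](C1)C2(C)C | intermediate (not isolated)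
14 | methyl 3-[(1R,2R,4S,4'S)-6'-(2-methoxy-2-oxoethylidene)-3,3-dimethyl-4'-(2-methylpropyl)spiro[bicyclo[2.2.1]heptane-2,2'-oxan]-5'-yl]-3-oxopropanoate, C5' and alkene geometry not defined | CC(C)C[C@H]1C[C@@]2(OC(=CC(=O)OC)C1C(=O)CC(=O)OC)[C@@H]1CC[C@@H](C1)C2(C)C | intermediate (not isolated)
15 | methyl (1R,2R,4S,4'S)-5',7'-dihydroxy-3,3-dimethyl-4'-(2-methylpropyl)spiro[bicyclo[2.2.1]heptane-2,2'-chromane]-6'-carboxylate | CC(C)C[C@H]1C[C@@]2(Oc3cc(O)c(C(=O)OC)c(O)c31)[C@@H]1CC[C@@H](C1)C2(C)C | intermediate
16 | (1R,2R,4S,4'S)-5',7'-dihydroxy-3,3-dimethyl-4'-(2-methylpropyl)spiro[bicyclo[2.2.1]heptane-2,2'-chromane]-6'-carboxylic acid | CC(C)C[C@H]1C[C@@]2(Oc3cc(O)c(C(=O)O)c(O)c31)[C@@H]1CC[C@@H](C1)C2(C)C | intermediate (not isolated)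
17 | (1R,2R,4S,4'S)-3,3-dimethyl-4'-(2-methylpropyl)spiro[bicyclo[2.2.1]heptane-2,2'-chromane]-5',7'-diol | CC(C)C[C@H]1C[C@@]2(Oc3cc(O)cc(O)c31)[C@@H]1CC[C@@H](C1)C2(C)C | intermediate
18 | 6',8'-bis[(dimethyliminio)methyl] derivative of 17, dichloride | CC(C)C[C@H]1C[C@@]2(Oc3c(C=[N+](C)C)c(O)c(C=[N+](C)C)c(O)c31)[C@@H]1CC[C@@H](C1)C2(C)C.[Cl-].[Cl-] | intermediate (not isolated)
19 | (1R,2R,4S,4'S)-5',7'-dihydroxy-3,3-dimethyl-4'-(2-methylpropyl)spiro[bicyclo[2.2.1]heptane-2,2'-chromane]-6',8'-dicarbaldehyde | CC(C)C[C@H]1C[C@@]2(Oc3c(C=O)c(O)c(C=O)c(O)c31)[C@@H]1CC[C@@H](C1)C2(C)C | target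

## Step count and least certain steps

Total: 8 steps. Longest linear sequence: 7 steps (steps 2 to 8, from anhydride 4); the camphene branch joins at step 4.

**Step 6 (key step).**
- **What may go wrong:** the acylation stage is the weak point. The acidic methylene of methyl malonyl chloride can transfer a proton to the silyl dienol ether or collapse to a ketene, so that 13 is desilylated back to 11 or acylated on oxygen. In the second stage, closure through the C5 enolate oxygen to a 2-pyranone may compete with the Claisen closure.
- **Fallback:** drop the malonyl activating group. Starting from 11, the silyl dienol ether 13 is made as before and acylated with acetyl chloride, which has no doubly activated methylene, to give the methyl ketone F1. Treatment with KOtBu in THF/t-BuOH then effects the classical cyclisation of a δ-keto ester to a cyclohexane-1,3-dione (methyl carbon C6 onto ester carbon C7), and aromatisation gives the diol directly. The same two bonds are formed, and the route is rejoined at 17, bypassing 15 and step 7.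

**Step 4.**
- **What may go wrong:** a β-branched primary organosamarium has to attack a neopentyl-type carbonyl, so reduction of the iodide to the alkane or of the ketone may outrun addition, and exo selectivity may be eroded.
- **Fallback:** use a more nucleophilic organometallic that cannot coexist with an ester. Starting from 6, iBu2AlH (CH2Cl2, −78 °C) gives the iodo alcohol F2, which is protected (t-BuMe2SiCl, imidazole) as the silyl ether F3. Iodine–lithium exchange (t-BuLi, Et2O/pentane, −78 °C), transmetalation with CeCl3 and addition to 3 give the exo-alkyl endo-carbinol F4. Bu4NF releases the diol F5, and oxidative lactonisation (TEMPO (2,2,6,6-tetramethylpiperidin-1-oxyl) cat., PhI(OAc)2, CH2Cl2) returns to the route at 8.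

**Step 8.**
- **What may go wrong:** the first iminium group may deactivate the ring enough for the second formylation to stall, or the acidic medium may ionise the C2–O1 bond with skeletal rearrangement.
- **Fallback:** keep the C6 carbon of the key step as the first formyl group and introduce the second under basic conditions. Starting from 15, silylation (t-BuMe2SiOTf, 2,6-lutidine) gives the bis-silyl ether ester F6, iBu2AlH gives the benzylic alcohol F7, and MnO2 gives the aldehyde F8. Bu4NF/AcOH releases the 6-formyl-5,7-diol F9, and ortho-formylation at C8 with MgCl2, Et3N and paraformaldehyde (MeCN, reflux) returns to the route at 19.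

**Step 5.**
- **What may go wrong:** the ester enolate may deprotonate the lactone instead of adding, or the dehydration may give mixtures of the endocyclic enol ether and the Z isomer.
- **Fallback:** build the enoate from the enol ether side. Starting from 8, Petasis methylenation (Cp2TiMe2, toluene, 70 °C) gives the exocyclic enol ether F10. Acylation with trichloroacetyl chloride and pyridine gives the β-alkoxyvinyl trichloromethyl ketone F11, and haloform-type cleavage with NaOMe in MeOH returns to the route at 11.

## Further compounds

F1 | step 6 | methyl 2-[5'-acetyl-3,3-dimethyl-4'-(2-methylpropyl)spiro[bicyclo[2.2.1]heptane-2,2'-oxan]-6'-ylidene]acetate, ring stereocentres as in 11, C5' and alkene geometry not defined | CC(C)C[C@H]1C[C@@]2(OC(=CC(=O)OC)C1C(C)=O)[C@@H]1CC[C@@H](C1)C2(C)C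
F2 | step 4 | (3R)-3-(iodomethyl)-5-methylhexan-1-ol | CC(C)C[C@H](CCO)CI
F3 | step 4 | tert-butyl{[(3R)-3-(iodomethyl)-5-methylhexyl]oxy}dimethylsilane | CC(C)C[C@H](CCO[Si](C)(C)C(C)(C)C)CI
F4 | step 4 | (1R,2R,4S)-2-[(2R)-2-(2-{[tert-butyl(dimethyl)silyl]oxy}ethyl)-4-methylpentyl]-3,3-dimethylbicyclo[2.2.1]heptan-2-ol (alkyl exo, hydroxyl endo) | CC(C)C[C@H](CCO[Si](C)(C)C(C)(C)C)C[C@@]1(O)[C@@H]2CC[C@@H](C2)C1(C)C
F5 | step 4 | (1R,2R,4S)-2-[(2R)-2-(2-hydroxyethyl)-4-methylpentyl]-3,3-dimethylbicyclo[2.2.1]heptan-2-ol | CC(C)C[C@H](CCO)C[C@@]1(O)[C@@H]2CC[C@@H](C2)C1(C)C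
F6 | step 8 | bis(tert-butyldimethylsilyl) ether of 15 | CC(C)C[C@H]1C[C@@]2(Oc3cc(O[Si](C)(C)C(C)(C)C)c(C(=O)OC)c(O[Si](C)(C)C(C)(C)C)c31)[C@@H]1CC[C@@H](C1)C2(C)C
F7 | step 8 | 6'-(hydroxymethyl) analogue of F6 | CC(C)C[C@H]1C[C@@]2(Oc3cc(O[Si](C)(C)C(C)(C)C)c(CO)c(O[Si](C)(C)C(C)(C)C)c31)[C@@H]1CC[C@@H](C1)C2(C)C
F8 | step 8 | 6'-formyl analogue of F6 | CC(C)C[C@H]1C[C@@]2(Oc3cc(O[Si](C)(C)C(C)(C)C)c(C=O)c(O[Si](C)(C)C(C)(C)C)c31)[C@@H]1CC[C@@H](C1)C2(C)C
F9 | step 8 | (1R,2R,4S,4'S)-5',7'-dihydroxy-3,3-dimethyl-4'-(2-methylpropyl)spiro[bicyclo[2.2.1]heptane-2,2'-chromane]-6'-carbaldehyde | CC(C)C[C@H]1C[C@@]2(Oc3cc(O)c(C=O)c(O)c31)[C@@H]1CC[C@@H](C1)C2(C)C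
F10 | step 5 | 6'-methylidene analogue of 8: 3,3-dimethyl-6'-methylidene-4'-(2-methylpropyl)spiro[bicyclo[2.2.1]heptane-2,2'-oxane], stereocentres as in 8 | CC(C)C[C@H]1C[C@@]2(OC(=C)C1)[C@@H]1CC[C@@H](C1)C2(C)C
F11 | step 5 | (E)-1,1,1-trichloro-3-[3,3-dimethyl-4'-(2-methylpropyl)spiro[bicyclo[2.2.1]heptane-2,2'-oxan]-6'-ylidene]propan-2-one, stereocentres as in 11 | CC(C)C[C@H]1C[C@@]2(O/C(=C/C(=O)C(Cl)(Cl)Cl)C1)[C@@H]1CC[C@@H](C1)C2(C)C
A1 | alternative 1 | 1-(2-fluoro-4,6-dimethoxyphenyl)ethan-1-one | CC(=O)c1c(F)cc(OC)cc1OC
A2 | alternative 1 | (1R,2R,4S)-5',7'-dimethoxy-3,3-dimethylspiro[bicyclo[2.2.1]heptane-2,2'-chroman]-4'-one (O1 endo) | O=C1C[C@@]2(Oc3cc(OC)cc(OC)c31)[C@@H]1CC[C@@H](C1)C2(C)C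
A3 | alternative 2 | (1R,2R,4S)-2-ethenyl-2-[3,5-dimethoxy-2-(4-methylpent-1-en-2-yl)phenoxy]-3,3-dimethylbicyclo[2.2.1]heptane (aryloxy endo) | C=C[C@@]1(Oc2cc(OC)cc(OC)c2C(=C)CC(C)C)[C@@H]2CC[C@@H](C2)C1(C)C
A4 | alternative 2 | 5',7'-dimethoxy-3,3-dimethyl-4'-(2-methylpropyl)spiro[bicyclo[2.2.1]heptane-2,2'-chromene] (O1 endo, bridgeheads as in 3) | CC(C)CC1=C[C@@]2(Oc3cc(OC)cc(OC)c31)[C@@H]1CC[C@@H](C1)C2(C)C
A5 | alternative 3 | (1R,2R,4S)-2-[(2S)-2-(2,4-dimethoxyphenyl)-4-methylpentyl]-3,3-dimethylbicyclo[2.2.1]heptan-2-ol (hydroxyl endo) | CC(C)C[C@@H](C[C@@]1(O)[C@@H]2CC[C@@H](C2)C1(C)C)c1ccc(OC)cc1OC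
A6 | alternative 3 | (1R,2R,4S,4'S)-5',7'-dimethoxy-3,3-dimethyl-4'-(2-methylpropyl)spiro[bicyclo[2.2.1]heptane-2,2'-chromane] | CC(C)C[C@H]1C[C@@]2(Oc3cc(OC)cc(OC)c31)[C@@H]1CC[C@@H](C1)C2(C)C
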